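If one nucleophile made one target, the ochre run, with 0.53 M of nucleophile against 0.50 M of electrophile, should end with its electrophile gone. Yet at 90.0 s it still shows 26.2% electrophile and 53.7% target, and these readings have nearly stopped moving.

| setting | ochre | green | red | winter | midnight | dawn |
|---|---|---|---|---|---|---|
| electrophile | 0.50 M | 0.50 M | 0.50 M | 0.50 M | 0.50 M | 0.50 M |
| nucleophile | 0.53 M | 0.56 M | 0.59 M | 0.470 M | 0.620 M | 0.800 M |
| remark | run made earlier | run made earlier | run made earlier |  |  |  |
| time |  |  |  | 3.0 min | 3.0 min | 3.0 min |

| run | time / s | electrophile / % | target / % |
|---|---|---|---|
| ochre | 25.0 | 31.7 | 50.6 |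
| ochre | 50.0 | 27.6 | 52.6 |
| ochre | 60.0 | 27.7 | 53.0 |
| ochre | 90.0 | 26.2 | 53.7 |
| green | 25.0 | 30.0 | 52.9 |
| green | 50.0 | 25.7 | 55.6 |
| green | 60.0 | 25.4 | 56.1 |
| green | 90.0 | 24.7 | 56.4 |
| red | 12.0 | 38.5 | 49.4 |
| red | 30.0 | 26.4 | 57.1 |
| red | 60.0 | 24.3 | 59.0 |
| red | 90.0 | 23.3 | 59.3 |

(each reading ± 0.3 percentage points)

- what has gone from electrophile into another species counts as reacted, even if it can come back

- part of the electrophile that has reacted at the end, winter
- part of the electrophile that has reacted at the end, midnight
- part of the electrophile that has reacted at the end, dawn
- what raising the concentration of nucleophile from its lowest to its highest value here does to the part of the electrophile that has reacted (changes below 5 percentage points count as none) (it rises / it falls / no change)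

The ochre target amounts to 0.269 M, which is half of the nucleophile charged, as if each target cost two nucleophiles. So I divide c(nucleophile) by two, then by c(electrophile), and call this the two-per-target share. It gives 53.0%, 56.0% and 59.0% for ochre, green and red, against last target readings of 53.7%, 56.4% and 59.3%. For the dawn flask the two-per-target share is 80.0%. Nucleophile is the limiting reagent in the asked flasks, since even the dawn charge falls short of the 1.00 M that two per electrophile needs.

Electrophile and target together leave a third pool, which on average over the last readings of the runs stands at 0.760 of the electrophile. I set target at the share, split the rest between electrophile and third pool in that ratio, and count as reacted what is not free electrophile. My reckoning gives 69.9% for winter, 78.4% for midnight and 88.6% for dawn.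

The forecast reads the runs differently, "this looks like an equilibrium", and gives 71%, 78.3% and 83.5%, with the trend: it rises. It lies close to my numbers for winter and midnight, but for dawn it stands lower than mine.

The flasks give 70.4%, 78.9% and 88.9%, and the trend is: it rises, by 18 percentage points.

    electrophile + nucleophile → acid set free + target (k = 0.260 M⁻¹ s⁻¹)
    nucleophile + acid set free ⇌ protonated nucleophile, settled at all times (K = 19000 M⁻¹)
    electrophile ⇌ dormant form (K = 0.740, k = 0.0220 s⁻¹)

In dawn, the share of 80.0% stands beside 80.5% of target at 3.00 min. A further flask, like midnight but with 2.5 M of nucleophile, has electrophile as its limiting reagent and ends with >99.9% of target; two per target then leaves 60.0% of its nucleophile charge, and it shows 60% free. In midnight, the forward step to the dormant form has a half-life of 0.53 min, short against the 3.0 min of the run. In midnight, the step to target uses electrophile at 7.3 times that forward rate just after the start, and at 0.014 times it at the asked time.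

Readings and results are calculated for an exercise.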